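**Assumption (remark on the chemistry):** the C7–C7' biaryl axis has one oxygen substituent and one hydrogen ortho on each ring and no descriptor in the target; it is taken to rotate freely at room temperature, so no axial descriptor is carried through the route.

## Analysis of the target

The target (27) is a 7,7'-linked biaryl of two C13 units with the same carbon skeleton. One is a 2-acetyl-1,8-dihydroxy-3-methylnaphthalene (rings A and B); the other is its 1,2-dihydro relative (aromatic ring C, partly saturated ring D with C3'=C4'). Ring D holds the only two stereocentres, C1' (S, benzylic carbinol) and C2' (R, acetyl-bearing). They are adjacent and trans, which corresponds to an anti aldol relationship between the C1' hydroxyl and the C2' ring substituent. Ring D is a β-hydroxy ketone whose dehydration would aromatise it to a second naphthalene, C2' is both α to a ketone and allylic, and C1' is a benzylic alcohol ortho to a phenol. Once ring D exists, acid, base and heat must therefore be kept away. Three phenols (two of them peri and hydrogen-bonded to the ring A acetyl group) and two methyl ketones create chemoselectivity problems for every hydride or carbon nucleophile. The difficulty is to tell two nearly identical halves apart and to introduce the stereocentres late and mildly. The strategy rests on the fact that rings B and C are both 3-aryl-6-methylsalicylate units (carboxyl carbon C1 or C1' on C8a or C8a', oxygen on C8 or C8', methyl carbon C4 or C4' on C4a or C4a'). C2 and C3 of ring A, with the acetyl and methyl groups, then correspond to a five-carbon β-methoxy enone inserted between the ester carbon and the lateral methyl of ring B.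

## Retrosynthetic reasoning

**27 from 26 (O–Si bonds).** The last operation should be the mildest available. All four hydroxyl groups are therefore released from silyl ethers with a buffered desilylating agent, since ring D tolerates neither the acid that acetal-type groups need nor hydrogenolysis. This fixes the protecting groups of the whole endgame.

**26 from 25 (C3'=C4').** Ring D is opened at its only double bond. This leaves a vinyl group on C4a' and an isopropenyl group on C2' in 25, which a ruthenium carbene can join to a six-membered ring without touching C1' or C2'. Cutting C1'–C8a' or C4'–C4a' instead would require aryl–carbon bond formation next to the stereocentres.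

**25 from 24 from 23 (C2' acyl–CH3).** The methyl of the ring D acetyl group is removed so that C2' carries an acyl group bound to a chiral auxiliary. Ring A already contains an aryl methyl ketone, so the methyl must come from a reagent that substitutes an activated acyl group and leaves ketones alone. The imide 23 is therefore converted into thioester 24, and this into ketone 25 with a methylcopper reagent.

**23 from 18 and 22 (C1'–C2').** C1'–C2' is an aldol bond between aldehyde 18 and the 3-methylbut-3-enoyl imide 22, whose α-carbon already bears the isopropenyl group. The trans ring relationship requires the anti aldol, and the (S)-benzyl auxiliary sets the absolute sense. Both stereocentres are set in this one step, late in the route.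

**18 from 13 (oxidation level and protecting groups).** The aldehyde carbon of 18 is the ring C ester carbon of 13. The acetal ethers are removed first (14) and replaced by silyl groups (16). Only then is the ester reduced (17) and the aldehyde formed (18), so that no free phenol meets hydride or oxidant. The ring A ketone is reduced and re-oxidised along the way.

**13 from 10 and 11 (C3–C4 and C1–C2).** Ring A is cut at the two bonds that join it to the enone 11. What remains is toluate 10, in which the lateral methyl is C4 and the ester carbon is C1. The forward step must deprotonate that one methyl group, add it to 11, and close the ring onto the ester so that the C1 hydroxyl ends up peri to the C8 oxygen. Ring C of 10 has a vinyl group where ring B has the methyl, so only one site can react.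

**10 from 5 and 8 (C7–C7').** The biaryl bond is cut so that the two rings are already different before they are joined: 5 carries the methyl group, 8 the vinyl group. A homocoupling of 5 followed by functionalisation of one of two equivalent methyl groups would need the same number of steps but would be statistical.

**8 from 5 (vinyl terminal carbon).** The vinyl group is the lateral methyl of 5 extended by one carbon, through the same benzylic anion chemistry that the annulation uses, followed by elimination of the amine 6.

**5 from 1 (carboxyl carbon).** The carboxyl carbon is introduced as a formyl group at the only free ortho position of phenol 1 (2), then protected (3), oxidised (4) and esterified (5). Bromine at the other ortho position becomes the coupling handle.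

**22 from 19 and 20.** The imide is the N-acylation product of auxiliary 20 with acid 19.

## Alternatives that were turned down

**Alternative 1:** Ring C is dissected into three alkynes. C7'–C8' comes from alkynylboronate A2 (the silylene-protected naphthalene half with a C≡C–B(OiPr)2 group on C7). C8a'–C4a' comes from enynyl carbinol A3, which already holds C1', C2', both stereocentres and the future C4a' vinyl group. C5'–C6' comes from acetylene A4. In the forward step A2 and A3 exchange isopropanol for a B–O tether, and Cp*RuCl(cod) couples the tethered alkynes and inserts A4. This forms C8'–C8a', C4a'–C5' and C6'–C7' and gives benzoxaborole A1; oxidation of the C–B bond and metathesis would follow.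
- For: the tether fixes the arene regiochemistry. The C8' oxygen arrives as boron, so ring C needs no phenol protection. The aldol that sets the stereocentres is run on an unhindered ynal, not on a doubly ortho-substituted benzaldehyde. On that last point this plan is stronger than the chosen one.
- Against: A3 is an enyne carrying a β-hydroxy ketone and an isopropenyl group, and the same ruthenium complex also promotes alkene–alkyne coupling and enyne cycloisomerisation. A4 must be taken up exactly once, against homotrimerisation. The sensitive aldol unit is carried through a metal-catalysed cycloaddition and a basic peroxide oxidation of boron. The naphthalene half A2, with its acetyl group, must still be built, most plausibly by the same toluate annulation, so no steps are saved.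
- Comparison: the chosen route keeps both stereocentres out of the synthesis until five steps from the end and makes all arene carbons from one cheap phenol.

**Alternative 2:** Rings B and C are both cut at C6–C7 and C4a–C8a (and the primed bonds). The C7–C7' bond is present from the start as the central bond of bis-dienol ether A6. Each ring takes C4a, C5, C6 and the methyl carbon from 4,4-dimethoxybutan-2-one A7. In the forward step TiCl4 promotes two cyclocondensations: each terminal diene carbon attacks an acetal carbon, each ester-bearing carbon attacks a ketone, and loss of methanol and water aromatises both rings to diester A5.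
- For: very short access to the biaryl bis-salicylate from acyclic materials, with no halogen, no transition metal and inherent methyl-ortho-to-ester regiochemistry. In step count to the biaryl it is stronger than the chosen route, which needs seven steps to 10.
- Against: A5 is symmetric, with an ester-activated methyl on both rings. The annulation needs exactly one, so differentiation would have to follow by statistical mono-functionalisation after protecting both phenols. The bis-diene is cross-conjugated and labile, two ring formations must both succeed (the second next to the first arene), and the 1,4-diketone liberated on partial desilylation can close to a furan.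
- Comparison: the chosen route differentiates the rings as 5 and 8 before they are joined and couples them without a statistical step.

**Alternative 3:** Ring B is cut at C8–C8a and C5–C4a. Ketene silyl acetal diene A9 supplies C5 to C8 (C8 as the acetal carbon, ring C on C7). Methyl but-2-ynoate A10 supplies C4a and C8a with the methyl and ester groups. In the forward step a [4+2] cycloaddition, followed by loss of methanol from the adduct, aromatises ring B to salicylate A8.
- For: ring C enters fully differentiated and at the aldehyde oxidation level (dioxolane). The later annulation substrate then has no second ester and no ester-conjugated styrene, and no reduction and re-oxidation is needed afterwards. On these points it is stronger than the chosen route.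
- Against: ring C, with four contiguous substituents, must be built first, then an α-aryl crotonate, then its hindered silyl ketene acetal. A10 is a sluggish, β-substituted dienophile that needs heat, under which the diene can suffer silyl and hydrogen shifts and the styrene can react as a competing 2π partner. A8 is still only the toluate, so the same annulation is needed afterwards and the linear sequence is longer.
- Comparison: the chosen route builds both rings from the single bromo salicylate 5 and accepts a reduction–oxidation pair in exchange.

Key step: step 8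

## Route

Ar (used in names from step 14 on) = 2-(tert-butyldimethylsilyloxy)-3-[7-acetyl-6-methyl-1,8-(di-tert-butylsilanediyldioxy)naphthalen-2-yl]-6-vinylphenyl, that is ring C bearing OTBS, the silylene-bridged naphthalene half and the vinyl group.

Step 1
Reactants: 1 2-bromo-5-methylphenol
Product: 2 3-bromo-2-hydroxy-6-methylbenzaldehyde
Conditions: MgCl2, Et3N, (CH2O)n, MeCN, reflux; aq. HCl work-up
Reagents that add atoms: paraformaldehyde (formaldehyde), C=O
Why: Magnesium-phenoxide-directed ortho-formylation (Casnati–Skattebøl reaction); bromine blocks the other ortho position, so the carbon can only enter between OH and CH3, which gives the 3-substituted 6-methylsalicyl pattern; a second formaldehyde accepts hydride from the benzylic alkoxide to give the aldehyde.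

Step 2
Reactants: 2 3-bromo-2-hydroxy-6-methylbenzaldehyde
Product: 3 3-bromo-2-(methoxymethoxy)-6-methylbenzaldehyde
Conditions: MOMCl, iPr2NEt, CH2Cl2, 0 °C to rt
Reagents that add atoms: chloromethyl methyl ether, COCCl
Why: O-alkylation of the hydrogen-bonded phenol; the methoxymethyl ether withstands amide bases, palladium coupling and the annulation and can be removed with dilute acid while the molecule is still robust.

Step 3
Reactants: 3 3-bromo-2-(methoxymethoxy)-6-methylbenzaldehyde
Product: 4 3-bromo-2-(methoxymethoxy)-6-methylbenzoic acid
Conditions: NaClO2, NaH2PO4, 2-methylbut-2-ene, t-BuOH/H2O, rt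
Reagents that add atoms: sodium chlorite, [Na+].[O-]Cl=O
Why: Pinnick oxidation is insensitive to the two ortho substituents and leaves the aryl bromide and the acetal ether alone; the alkene scavenges hypochlorous acid.

Step 4
Reactants: 4 3-bromo-2-(methoxymethoxy)-6-methylbenzoic acid
Product: 5 methyl 3-bromo-2-(methoxymethoxy)-6-methylbenzoate
Conditions: MeI, K2CO3, DMF, rt
Reagents that add atoms: iodomethane, CI
Why: SN2 alkylation of the carboxylate is not slowed by ortho hindrance and needs no acid; the methyl ester is both the activating group for lateral deprotonation and the electrophile of the later ring closure.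

Step 5
Reactants: 5 methyl 3-bromo-2-(methoxymethoxy)-6-methylbenzoate
Product: 6 methyl 3-bromo-6-[2-(dimethylamino)ethyl]-2-(methoxymethoxy)benzoate
Conditions: LiN(iPr)2 (1.1 equiv, commercial solution), THF, −78 °C; then CH2=NMe2+ I−, −78 °C to rt
Reagents that add atoms: N,N-dimethylmethyleneiminium iodide (Eschenmoser's salt), C=[N+](C)C.[I-]
Why: Lateral lithiation of the o-toluate gives the ester-stabilised benzylic anion within minutes at −78 °C, faster than the hindered amide can attack the aryl bromide; Mannich trapping adds the one carbon that becomes the vinyl terminus.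

Step 6
Reactants: 6 methyl 3-bromo-6-[2-(dimethylamino)ethyl]-2-(methoxymethoxy)benzoate
Product: 8 methyl 3-bromo-2-(methoxymethoxy)-6-vinylbenzoate, via trimethylammonium iodide 7 (not isolated)
Conditions: MeI, MeCN, rt; evaporate; DBU, MeCN, 50 °C
Reagents that add atoms: none
Why: Exhaustive methylation followed by Hofmann elimination; the β-hydrogens of 7 are benzylic and further acidified by the ortho ester, so an amidine base suffices; the methyl group has become the vinyl group that marks ring C.

Step 7
Reactants: 5 methyl 3-bromo-2-(methoxymethoxy)-6-methylbenzoate; 8 methyl 3-bromo-2-(methoxymethoxy)-6-vinylbenzoate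
Product: 10 dimethyl 2,2'-bis(methoxymethoxy)-4-methyl-4'-vinylbiphenyl-3,3'-dicarboxylate, via pinacol boronate 9 (not isolated)
Conditions: 5, B2pin2, PdCl2(dppf) (5 mol%), KOAc, 1,4-dioxane, 90 °C; then 8, aq. K3PO4, 80 °C
Reagents that add atoms: none
Why: Miyaura borylation of 5 and Suzuki–Miyaura cross-coupling with 8 in one flask; each partner has only one ortho substituent at the new C7–C7' bond, and esters, acetal ethers and the styrene are tolerated, so the two differentiated rings are joined without a statistical step.

Step 8
Reactants: 10 dimethyl 2,2'-bis(methoxymethoxy)-4-methyl-4'-vinylbiphenyl-3,3'-dicarboxylate; 11 (E)-4-methoxypent-3-en-2-one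
Product: 13 methyl 3-[7-acetyl-8-hydroxy-1-(methoxymethoxy)-6-methylnaphthalen-2-yl]-2-(methoxymethoxy)-6-vinylbenzoate, via open-chain aryl enone 12 (not isolated)
Conditions: LiN(iPr)2 (2.2 equiv, commercial solution), THF, −78 °C, 10 added to the base; then 11 (1.5 equiv), −78 °C to rt; aq. NH4Cl
Reagents that add atoms: none
Why: LiN(iPr)2 removes a proton from the only methyl group ortho to an ester (the future C4), giving a benzylic lithium species delocalised into the ester; ring C has a vinyl group at the corresponding position and cannot compete. The anion adds 1,4 to the methoxy-bearing carbon of 11 and methoxide is expelled, which forms C3–C4 and gives enone 12. A second equivalent of base removes the now doubly activated benzylic hydrogen, and the α-carbon of the resulting dienolate (C2) attacks the neighbouring ester carbon (C1) in a Dieckmann-type Claisen condensation, a 6-exo-trig closure at the ester carbonyl that forms C1–C2 and ring A; loss of methoxide and enolisation aromatise the ring to the 1-naphthol, hydrogen-bonded to the C2 acetyl group. The closest known reaction type is the Staunton–Weinreb annulation of o-toluate anions with β-methoxy enones to 2-acyl-3-methyl-1-naphthols. No stereocentre is formed. The step needs site selectivity (secured by the single ester-activated methyl), regioselectivity (acetyl on C2, methyl on C3, fixed by the polarity of 11) and chemoselectivity over the ring C ester and its conjugated vinyl group, for which 10 is added to the base at −78 °C so that the anion never meets neutral 10 and 11 follows at once as the better acceptor.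

Step 9
Reactants: 13 methyl 3-[7-acetyl-8-hydroxy-1-(methoxymethoxy)-6-methylnaphthalen-2-yl]-2-(methoxymethoxy)-6-vinylbenzoate
Product: 14 methyl 3-(7-acetyl-1,8-dihydroxy-6-methylnaphthalen-2-yl)-2-hydroxy-6-vinylbenzoate
Conditions: HCl, MeOH/THF, rt to 40 °C
Reagents that add atoms: none
Why: Acid-catalysed acetal exchange with methanol removes both methoxymethyl ethers, assisted by hydrogen bonding to the neighbouring ester carbonyl and peri hydroxyl; it is done here because ring D, once formed, would not survive acid.

Step 10
Reactants: 14 methyl 3-(7-acetyl-1,8-dihydroxy-6-methylnaphthalen-2-yl)-2-hydroxy-6-vinylbenzoate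
Product: 16 methyl 3-[7-acetyl-6-methyl-1,8-(di-tert-butylsilanediyldioxy)naphthalen-2-yl]-2-(tert-butyldimethylsilyloxy)-6-vinylbenzoate, via peri-silylene phenol 15 (not isolated)
Conditions: tBu2Si(OTf)2, 2,6-lutidine, CH2Cl2, 0 °C; then TBSOTf, 0 °C to rt
Reagents that add atoms: di-tert-butylsilyl bis(trifluoromethanesulfonate), CC(C)(C)[Si](OS(=O)(=O)C(F)(F)F)(OS(=O)(=O)C(F)(F)F)C(C)(C)C; tert-butyldimethylsilyl trifluoromethanesulfonate, CC(C)(C)[Si](C)(C)OS(=O)(=O)C(F)(F)F
Why: Silyl triflate silylation; the coplanar peri diol closes a strain-free six-membered dioxasiline, which should win over the seven-membered ring across the biaryl axis and avoids two bulky silyl groups side by side, and the remaining ring C phenol is capped as the TBS ether; all three O–Si bonds can later be cleaved together by fluoride.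

Step 11
Reactants: 16 methyl 3-[7-acetyl-6-methyl-1,8-(di-tert-butylsilanediyldioxy)naphthalen-2-yl]-2-(tert-butyldimethylsilyloxy)-6-vinylbenzoate
Product: 17 [2-(tert-butyldimethylsilyloxy)-3-[7-(1-hydroxyethyl)-6-methyl-1,8-(di-tert-butylsilanediyldioxy)naphthalen-2-yl]-6-vinylphenyl]methanol (mixture of carbinol epimers)
Conditions: iBu2AlH, CH2Cl2, −78 to 0 °C; aq. potassium sodium tartrate
Reagents that add atoms: none
Why: The aluminium hydride reduces the hindered ester to the benzylic alcohol and, unavoidably, the naphthyl ketone to the secondary alcohol, whose configuration is of no consequence; aryl silyl ethers and the styrene are untouched at low temperature.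

Step 12
Reactants: 17 [2-(tert-butyldimethylsilyloxy)-3-[7-(1-hydroxyethyl)-6-methyl-1,8-(di-tert-butylsilanediyldioxy)naphthalen-2-yl]-6-vinylphenyl]methanol
Product: 18 2-(tert-butyldimethylsilyloxy)-3-[7-acetyl-6-methyl-1,8-(di-tert-butylsilanediyldioxy)naphthalen-2-yl]-6-vinylbenzaldehyde
Conditions: Dess–Martin periodinane, CH2Cl2, rt
Reagents that add atoms: none
Why: Dess–Martin oxidation returns the secondary alcohol to the acetyl group and takes the primary alcohol to the aldehyde under neutral conditions; with all phenols silylated, quinone formation cannot interfere.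

Step 13
Reactants: 19 3-methylbut-3-enoic acid; 20 (S)-4-benzyloxazolidin-2-one
Product: 22 (S)-4-benzyl-3-(3-methylbut-3-enoyl)oxazolidin-2-one, via mixed pivalic anhydride 21 (not isolated)
Conditions: 19, t-BuCOCl, Et3N, THF, −20 °C; 20, n-BuLi, THF, −78 °C; combine, −78 to 0 °C
Reagents that add atoms: none
Why: N-acylation of the lithiated oxazolidinone by the mixed anhydride, which is attacked at its less hindered acyl group; low temperature keeps the β,γ-double bond from moving into conjugation.

Step 14
Reactants: 18 2-(tert-butyldimethylsilyloxy)-3-[7-acetyl-6-methyl-1,8-(di-tert-butylsilanediyldioxy)naphthalen-2-yl]-6-vinylbenzaldehyde; 22 (S)-4-benzyl-3-(3-methylbut-3-enoyl)oxazolidin-2-one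
Product: 23 (S)-4-benzyl-3-[(2R,3S)-3-Ar-2-(prop-1-en-2-yl)-3-(trimethylsilyloxy)propanoyl]oxazolidin-2-one
Conditions: MgCl2 (20 mol%), Et3N, Me3SiCl, EtOAc, rt
Reagents that add atoms: chlorotrimethylsilane, C[Si](C)(C)Cl
Why: Magnesium-halide-catalysed direct anti-aldol of an N-acyloxazolidinone with a non-enolisable aromatic aldehyde; the chelated Z magnesium enolate reacts at its α-carbon through a closed boat-like transition state on the face away from the benzyl group (C2' becomes R), with the aryl group placed anti (C1' becomes S). Silylation of the aldolate releases the magnesium and blocks retro-aldol.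

Step 15
Reactants: 23 (S)-4-benzyl-3-[(2R,3S)-3-Ar-2-(prop-1-en-2-yl)-3-(trimethylsilyloxy)propanoyl]oxazolidin-2-one
Product: 24 S-ethyl (2R,3S)-3-Ar-2-(prop-1-en-2-yl)-3-(trimethylsilyloxy)propanethioate
Conditions: EtSH (excess), n-BuLi, THF, 0 °C
Reagents that add atoms: lithium ethanethiolate, [Li+].CC[S-] (made in the flask from ethanethiol, CCS, and n-BuLi)
Why: Transthioesterification; the soft thiolate attacks the exocyclic acyl carbon and releases the auxiliary, and the excess thiol keeps the medium weakly basic so that the C2' hydrogen, α to the carbonyl and allylic, is not removed.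

Step 16
Reactants: 24 S-ethyl (2R,3S)-3-Ar-2-(prop-1-en-2-yl)-3-(trimethylsilyloxy)propanethioate
Product: 25 (3R,4S)-4-Ar-3-(prop-1-en-2-yl)-4-(trimethylsilyloxy)butan-2-one
Conditions: Me2CuLi (from MeLi and CuI), Et2O, −78 to −40 °C
Reagents that add atoms: lithium dimethylcuprate, [Li+].C[Cu-]C (made in the flask from methyllithium, [Li]C, and CuI)
Why: Acyl substitution of a thioester by a Gilman cuprate gives the methyl ketone at a temperature at which cuprates add neither to the product nor to the hindered ring A ketone; this is the reason for going through a thioester and not through an amide that would need a Grignard reagent.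

Step 17
Reactants: 25 (3R,4S)-4-Ar-3-(prop-1-en-2-yl)-4-(trimethylsilyloxy)butan-2-one
Product: 26 1-[(1S,2R)-7-[7-acetyl-6-methyl-1,8-(di-tert-butylsilanediyldioxy)naphthalen-2-yl]-8-(tert-butyldimethylsilyloxy)-3-methyl-1-(trimethylsilyloxy)-1,2-dihydronaphthalen-2-yl]ethan-1-one
Conditions: second-generation Hoveyda–Grubbs catalyst (10 mol%), 1,4-benzoquinone (20 mol%), toluene, 60 °C
Reagents that add atoms: none
Why: Ring-closing metathesis between the styrene and the 1,1-disubstituted alkene closes six-membered ring D as a trisubstituted, arene-conjugated alkene with loss of ethylene; benzoquinone suppresses ruthenium hydride species that could move the double bonds, and the stereocentres are not involved.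

Step 18
Reactants: 26 1-[(1S,2R)-7-[7-acetyl-6-methyl-1,8-(di-tert-butylsilanediyldioxy)naphthalen-2-yl]-8-(tert-butyldimethylsilyloxy)-3-methyl-1-(trimethylsilyloxy)-1,2-dihydronaphthalen-2-yl]ethan-1-one
Product: 27 1-[(1S,2R)-7-(7-acetyl-1,8-dihydroxy-6-methylnaphthalen-2-yl)-1,8-dihydroxy-3-methyl-1,2-dihydronaphthalen-2-yl]ethan-1-one (target)
Conditions: Bu4NF, AcOH, THF, 0 °C
Reagents that add atoms: none
Why: Fluoride cleaves the aryl silyl ether, the silylene and the trimethylsilyl ether; acetic acid protonates the phenoxides and the alkoxide as they form, so that neither base-induced elimination nor retro-aldol can start in ring D.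

## Compound list

1 | 2-bromo-5-methylphenol | Cc1ccc(Br)c(O)c1 | starting material
2 | 3-bromo-2-hydroxy-6-methylbenzaldehyde | Cc1ccc(Br)c(O)c1C=O | intermediate
3 | 3-bromo-2-(methoxymethoxy)-6-methylbenzaldehyde | Cc1ccc(Br)c(OCOC)c1C=O | intermediate
4 | 3-bromo-2-(methoxymethoxy)-6-methylbenzoic acid | Cc1ccc(Br)c(OCOC)c1C(=O)O | intermediate
5 | methyl 3-bromo-2-(methoxymethoxy)-6-methylbenzoate | COC(=O)c1c(C)ccc(Br)c1OCOC | intermediate
6 | methyl 3-bromo-6-[2-(dimethylamino)ethyl]-2-(methoxymethoxy)benzoate | COC(=O)c1c(CCN(C)C)ccc(Br)c1OCOC | intermediate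
7 | 2-[4-bromo-2-(methoxycarbonyl)-3-(methoxymethoxy)phenyl]-N,N,N-trimethylethan-1-aminium iodide | COC(=O)c1c(CC[N+](C)(C)C)ccc(Br)c1OCOC.[I-] | intermediate (not isolated)
8 | methyl 3-bromo-2-(methoxymethoxy)-6-vinylbenzoate | COC(=O)c1c(C=C)ccc(Br)c1OCOC | intermediate
9 | methyl 2-(methoxymethoxy)-6-methyl-3-(4,4,5,5-tetramethyl-1,3,2-dioxaborolan-2-yl)benzoate | COC(=O)c1c(C)ccc(B2OC(C)(C)C(C)(C)O2)c1OCOC | intermediate (not isolated)
10 | dimethyl 2,2'-bis(methoxymethoxy)-4-methyl-4'-vinylbiphenyl-3,3'-dicarboxylate | COC(=O)c1c(C)ccc(-c2ccc(C=C)c(C(=O)OC)c2OCOC)c1OCOC | intermediate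
11 | (E)-4-methoxypent-3-en-2-one | CO/C(C)=C/C(C)=O | starting material
12 | dimethyl 2,2'-bis(methoxymethoxy)-4-(2-methyl-4-oxopent-2-en-1-yl)-4'-vinylbiphenyl-3,3'-dicarboxylate (alkene geometry not defined) | COC(=O)c1c(CC(C)=CC(C)=O)ccc(-c2ccc(C=C)c(C(=O)OC)c2OCOC)c1OCOC | intermediate (not isolated)
13 | methyl 3-[7-acetyl-8-hydroxy-1-(methoxymethoxy)-6-methylnaphthalen-2-yl]-2-(methoxymethoxy)-6-vinylbenzoate | CC(=O)c1c(C)cc2ccc(-c3ccc(C=C)c(C(=O)OC)c3OCOC)c(OCOC)c2c1O | intermediate
14 | methyl 3-(7-acetyl-1,8-dihydroxy-6-methylnaphthalen-2-yl)-2-hydroxy-6-vinylbenzoate | CC(=O)c1c(C)cc2ccc(-c3ccc(C=C)c(C(=O)OC)c3O)c(O)c2c1O | intermediate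
15 | methyl 3-[7-acetyl-6-methyl-1,8-(di-tert-butylsilanediyldioxy)naphthalen-2-yl]-2-hydroxy-6-vinylbenzoate | CC(=O)c1c(C)cc2ccc(-c3ccc(C=C)c(C(=O)OC)c3O)c3O[Si](C(C)(C)C)(C(C)(C)C)Oc1c23 | intermediate (not isolated)
16 | methyl 3-[7-acetyl-6-methyl-1,8-(di-tert-butylsilanediyldioxy)naphthalen-2-yl]-2-(tert-butyldimethylsilyloxy)-6-vinylbenzoate | CC(=O)c1c(C)cc2ccc(-c3ccc(C=C)c(C(=O)OC)c3O[Si](C)(C)C(C)(C)C)c3O[Si](C(C)(C)C)(C(C)(C)C)Oc1c23 | intermediate
17 | [2-(tert-butyldimethylsilyloxy)-3-[7-(1-hydroxyethyl)-6-methyl-1,8-(di-tert-butylsilanediyldioxy)naphthalen-2-yl]-6-vinylphenyl]methanol (mixture of carbinol epimers) | CC(O)c1c(C)cc2ccc(-c3ccc(C=C)c(CO)c3O[Si](C)(C)C(C)(C)C)c3O[Si](C(C)(C)C)(C(C)(C)C)Oc1c23 | intermediate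
18 | 2-(tert-butyldimethylsilyloxy)-3-[7-acetyl-6-methyl-1,8-(di-tert-butylsilanediyldioxy)naphthalen-2-yl]-6-vinylbenzaldehyde | CC(=O)c1c(C)cc2ccc(-c3ccc(C=C)c(C=O)c3O[Si](C)(C)C(C)(C)C)c3O[Si](C(C)(C)C)(C(C)(C)C)Oc1c23 | intermediate
19 | 3-methylbut-3-enoic acid | C=C(C)CC(=O)O | starting material
20 | (S)-4-benzyloxazolidin-2-one | O=C1N[C@@H](Cc2ccccc2)CO1 | starting material
21 | 3-methylbut-3-enoic pivalic anhydride | C=C(C)CC(=O)OC(=O)C(C)(C)C | intermediate (not isolated)
22 | (S)-4-benzyl-3-(3-methylbut-3-enoyl)oxazolidin-2-one | C=C(C)CC(=O)N1[C@@H](Cc2ccccc2)COC1=O | intermediate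
23 | (S)-4-benzyl-3-[(2R,3S)-3-Ar-2-(prop-1-en-2-yl)-3-(trimethylsilyloxy)propanoyl]oxazolidin-2-one | CC(=O)c1c(C)cc2ccc(-c3ccc(C=C)c([C@@H](O[Si](C)(C)C)[C@H](C(=O)N4[C@@H](Cc5ccccc5)COC4=O)C(C)=C)c3O[Si](C)(C)C(C)(C)C)c3O[Si](C(C)(C)C)(C(C)(C)C)Oc1c23 | intermediate
24 | S-ethyl (2R,3S)-3-Ar-2-(prop-1-en-2-yl)-3-(trimethylsilyloxy)propanethioate | CC(=O)c1c(C)cc2ccc(-c3ccc(C=C)c([C@@H](O[Si](C)(C)C)[C@H](C(=O)SCC)C(C)=C)c3O[Si](C)(C)C(C)(C)C)c3O[Si](C(C)(C)C)(C(C)(C)C)Oc1c23 | intermediate
25 | (3R,4S)-4-Ar-3-(prop-1-en-2-yl)-4-(trimethylsilyloxy)butan-2-one | CC(=O)c1c(C)cc2ccc(-c3ccc(C=C)c([C@@H](O[Si](C)(C)C)[C@H](C(C)=O)C(C)=C)c3O[Si](C)(C)C(C)(C)C)c3O[Si](C(C)(C)C)(C(C)(C)C)Oc1c23 | intermediate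
26 | 1-[(1S,2R)-7-[7-acetyl-6-methyl-1,8-(di-tert-butylsilanediyldioxy)naphthalen-2-yl]-8-(tert-butyldimethylsilyloxy)-3-methyl-1-(trimethylsilyloxy)-1,2-dihydronaphthalen-2-yl]ethan-1-one | CC(=O)c1c(C)cc2ccc(-c3ccc4c(c3O[Si](C)(C)C(C)(C)C)[C@@H](O[Si](C)(C)C)[C@H](C(C)=O)C(C)=C4)c3O[Si](C(C)(C)C)(C(C)(C)C)Oc1c23 | intermediate
27 | 1-[(1S,2R)-7-(7-acetyl-1,8-dihydroxy-6-methylnaphthalen-2-yl)-1,8-dihydroxy-3-methyl-1,2-dihydronaphthalen-2-yl]ethan-1-one | CC(=O)c1c(C)cc2ccc(-c3ccc4c(c3O)[C@@H](O)[C@H](C(C)=O)C(C)=C4)c(O)c2c1O | target

## Step count and weak points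

Total: 18 steps. Longest linear sequence: 17 steps (steps 1 to 12 and 14 to 18, from 1 to 27); step 13 prepares the imide on the side.

**Step 8 (key step).** The benzylic anion may be consumed intermolecularly, by addition to the ester-conjugated vinyl group or to an ester of a second molecule, or be quenched by proton transfer from the acetyl methyl of 11; the outcome would be oligomerisation or recovery of 10. Fallback: change the order of annulation and biaryl coupling. Setting out from 5 and 11, the same LiN(iPr)2-mediated annulation on the simple bromo toluate, which has neither styrene nor second ester, should give 1-[7-bromo-1-hydroxy-8-(methoxymethoxy)-3-methylnaphthalen-2-yl]ethan-1-one F1. Bromide 8 is converted with B2pin2, PdCl2(dppf) and KOAc into methyl 2-(methoxymethoxy)-3-(4,4,5,5-tetramethyl-1,3,2-dioxaborolan-2-yl)-6-vinylbenzoate F2. Suzuki–Miyaura coupling of F1 with F2 (zerovalent palladium generated from Pd(OAc)2 and SPhos, K3PO4, aqueous dioxane) returns to the route at 13.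

**Step 14.** Addition to the doubly ortho-substituted aldehyde may be slow. The magnesium dienolate would then have time to isomerise to the conjugated imide or to react at its γ-carbon, and the anti/syn or facial control may erode. Fallback: setting out from 18 and 22, the preformed Z dibutylboron enolate of 22 (Bu2BOTf, iPr2NEt, CH2Cl2) is added at −78 °C to 18 precomplexed with Et2AlCl. This is an open transition state with an activated aldehyde, anti-selective and using the same chelate-controlled enolate face. It should give the free carbinol (S)-4-benzyl-3-[(2R,3S)-3-Ar-3-hydroxy-2-(prop-1-en-2-yl)propanoyl]oxazolidin-2-one F3. Silylation with Me3SiCl and imidazole returns to the route at 23.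

**Step 15.** The thiolate may act as a base on the C2' hydrogen, causing epimerisation or migration of the isopropenyl double bond into conjugation; the trimethylsilyl ether may also be lost. Fallback: a Lewis-acidic amide exchange in place of the thiolate. Setting out from 23, the trimethylsilyl ether is cleaved with citric acid in methanol to F3. Me2AlN(OMe)Me (from Me3Al and MeNHOMe·HCl), directed by the free hydroxyl, gives (2R,3S)-3-Ar-3-hydroxy-N-methoxy-N-methyl-2-(prop-1-en-2-yl)propanamide F4. MeMgBr at −40 °C, where the doubly ortho-substituted ring A ketone should be enolised rather than attacked and the tetrahedral adduct shields C2' until work-up, gives (3R,4S)-4-Ar-4-hydroxy-3-(prop-1-en-2-yl)butan-2-one F5. Me3SiCl and imidazole return to the route at 25.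

**Step 17.** Ruthenium hydride species may move the isopropenyl or the new C3'=C4' double bond, after which loss of silanol would aromatise ring D; closure onto the 1,1-disubstituted alkene next to a fully substituted carbon may also be sluggish. Fallback: close the ring one step earlier, on the less enolisable thioester. Setting out from 24, metathesis under the same catalyst should give S-ethyl (1S,2R)-7-[7-acetyl-6-methyl-1,8-(di-tert-butylsilanediyldioxy)naphthalen-2-yl]-8-(tert-butyldimethylsilyloxy)-3-methyl-1-(trimethylsilyloxy)-1,2-dihydronaphthalene-2-carbothioate F6. Me2CuLi at −78 °C then returns to the route at 26.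

**Step 18.** Ionisation of the benzylic C1'–O bond, assisted by the freed ortho phenol, or enolisation at C2' may lead to dehydration and aromatisation of ring D, to epimerisation, or to retro-aldol cleavage. Fallback: remove the silyl groups before ring D exists. Setting out from 25, Bu4NF and AcOH should give (3R,4S)-4-[3-(7-acetyl-1,8-dihydroxy-6-methylnaphthalen-2-yl)-2-hydroxy-6-vinylphenyl]-4-hydroxy-3-(prop-1-en-2-yl)butan-2-one F7, in which elimination cannot aromatise anything. Ring-closing metathesis with the second-generation Hoveyda–Grubbs catalyst under neutral conditions is then the last step and returns to the route at 27.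

## Further compounds

F1 | step 8 | 1-[7-bromo-1-hydroxy-8-(methoxymethoxy)-3-methylnaphthalen-2-yl]ethan-1-one | CC(=O)c1c(C)cc2ccc(Br)c(OCOC)c2c1O
F2 | step 8 | methyl 2-(methoxymethoxy)-3-(4,4,5,5-tetramethyl-1,3,2-dioxaborolan-2-yl)-6-vinylbenzoate | COC(=O)c1c(C=C)ccc(B2OC(C)(C)C(C)(C)O2)c1OCOC
F3 | step 14 | (S)-4-benzyl-3-[(2R,3S)-3-Ar-3-hydroxy-2-(prop-1-en-2-yl)propanoyl]oxazolidin-2-one | CC(=O)c1c(C)cc2ccc(-c3ccc(C=C)c([C@@H](O)[C@H](C(=O)N4[C@@H](Cc5ccccc5)COC4=O)C(C)=C)c3O[Si](C)(C)C(C)(C)C)c3O[Si](C(C)(C)C)(C(C)(C)C)Oc1c23
F4 | step 15 | (2R,3S)-3-Ar-3-hydroxy-N-methoxy-N-methyl-2-(prop-1-en-2-yl)propanamide | CC(=O)c1c(C)cc2ccc(-c3ccc(C=C)c([C@@H](O)[C@H](C(=O)N(C)OC)C(C)=C)c3O[Si](C)(C)C(C)(C)C)c3O[Si](C(C)(C)C)(C(C)(C)C)Oc1c23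
F5 | step 15 | (3R,4S)-4-Ar-4-hydroxy-3-(prop-1-en-2-yl)butan-2-one | CC(=O)c1c(C)cc2ccc(-c3ccc(C=C)c([C@@H](O)[C@H](C(C)=O)C(C)=C)c3O[Si](C)(C)C(C)(C)C)c3O[Si](C(C)(C)C)(C(C)(C)C)Oc1c23
F6 | step 17 | S-ethyl (1S,2R)-7-[7-acetyl-6-methyl-1,8-(di-tert-butylsilanediyldioxy)naphthalen-2-yl]-8-(tert-butyldimethylsilyloxy)-3-methyl-1-(trimethylsilyloxy)-1,2-dihydronaphthalene-2-carbothioate | CC(=O)c1c(C)cc2ccc(-c3ccc4c(c3O[Si](C)(C)C(C)(C)C)[C@@H](O[Si](C)(C)C)[C@H](C(=O)SCC)C(C)=C4)c3O[Si](C(C)(C)C)(C(C)(C)C)Oc1c23
F7 | step 18 | (3R,4S)-4-[3-(7-acetyl-1,8-dihydroxy-6-methylnaphthalen-2-yl)-2-hydroxy-6-vinylphenyl]-4-hydroxy-3-(prop-1-en-2-yl)butan-2-one | CC(=O)c1c(C)cc2ccc(-c3ccc(C=C)c([C@@H](O)[C@H](C(C)=O)C(C)=C)c3O)c(O)c2c1O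
A1 | alternative 1 | ring C benzoxaborole isopropyl ester carrying the silylene-protected naphthalene half, the C4a' vinyl group and the anti aldol side chain | C=Cc1ccc(-c5ccc6cc(C)c(C(C)=O)c7O[Si](C(C)(C)C)(C(C)(C)C)Oc5c67)c3c1[C@@H](OB3OC(C)C)[C@H](C(C)=O)C(C)=C
A2 | alternative 1 | diisopropyl [[7-acetyl-6-methyl-1,8-(di-tert-butylsilanediyldioxy)naphthalen-2-yl]ethynyl]boronate | CC(C)OB(OC(C)C)C#Cc1ccc2cc(C)c(C(C)=O)c3O[Si](C(C)(C)C)(C(C)(C)C)Oc1c23
A3 | alternative 1 | (3R,4S)-4-hydroxy-3-(prop-1-en-2-yl)oct-7-en-5-yn-2-one | C=CC#C[C@@H](O)[C@H](C(C)=O)C(C)=C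
A4 | alternative 1 | acetylene | C#C
A5 | alternative 2 | dimethyl 2,2'-dihydroxy-4,4'-dimethylbiphenyl-3,3'-dicarboxylate | COC(=O)c1c(C)ccc(-c2ccc(C)c(C(=O)OC)c2O)c1O
A6 | alternative 2 | 1,8-dimethoxy-1,3,6,8-tetrakis(trimethylsilyloxy)octa-1,3,5,7-tetraene | COC(O[Si](C)(C)C)=CC(O[Si](C)(C)C)=CC=C(O[Si](C)(C)C)C=C(OC)O[Si](C)(C)C
A7 | alternative 2 | 4,4-dimethoxybutan-2-one | CC(=O)CC(OC)OC
A8 | alternative 3 | methyl 3-[3-(1,3-dioxolan-2-yl)-2-(methoxymethoxy)-4-vinylphenyl]-2-hydroxy-6-methylbenzoate | COC(=O)c1c(C)ccc(-c2ccc(C=C)c(C3OCCO3)c2OCOC)c1O
A9 | alternative 3 | [2-[3-(1,3-dioxolan-2-yl)-2-(methoxymethoxy)-4-vinylphenyl]-1-methoxybuta-1,3-dien-1-yl]oxytrimethylsilane | C=CC(=C(OC)O[Si](C)(C)C)c1ccc(C=C)c(C2OCCO2)c1OCOC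
A10 | alternative 3 | methyl but-2-ynoate | CC#CC(=O)OC
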